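**Retrosynthetic overview**
1. The oxirane (ring E, C14–O15–C16) is made last, by hydroxyl-directed epoxidation of a C14=C16 alkene. The directing C18–OH comes from reagent-controlled reduction of a C18 enone.
2. The halves are joined at C13–C14. A west C13 alkyllithium adds to the C14 carbonyl of an east cycloheptenone, and oxidative 1,3-transposition then moves the oxygen to C18.
3. The west half rests on one feature. C2 is the gem-dimethyl tertiary ether carbon of the oxepane (ring A: O4, C2, C35, C34, C33, C31, C5), bonded to O4 and C35, and it is the carbonyl carbon of acetone. It is carried on O4 as a mixed methyl ketal, and ring A is closed through the C2–C35 bond by a (Z)-vinylsilane on C33.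
4. Cyclohexane ring B comes from an arene. A CBS reduction creates a temporary C8 carbinol whose configuration is relayed to C11, C31 and C5. After ring closure, C8 is set by MeLi and C35–OH by epoxidation and hydride opening.
5. East half: (R)-linalool supplies C25 and gives cyclopentene ring D by metathesis; a second metathesis closes cycloheptenone ring C. Order of ring formation: B, then A; D, then C; E last.

Key step: step 14

Remark: atoms are labelled C1–O36 by their position in the target SMILES. In the west half α is the face of the angular methyl C32; in the east half α is the face of H21 and H22. C14 of compound 43 forms without control, is drawn without configuration, and becomes sp2 in step 30.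

**Reagent for C33–C35**

Step 1
Reactants: 1 3-(trimethylsilyl)prop-2-yn-1-ol
Product: 2 (Z)-3-(trimethylsilyl)prop-2-en-1-ol
Conditions: H2 (1 atm), Pd/CaCO3 poisoned with Pb(OAc)2, quinoline, hexane–EtOAc, rt
Reagents that add atoms: none
Why: Syn semihydrogenation of the alkynylsilane on poisoned palladium should stop at the (Z)-vinylsilane, which fixes the alkene geometry needed in step 14.

Step 2
Reactants: 2 (Z)-3-(trimethylsilyl)prop-2-en-1-ol
Product: 3 (Z)-3-bromo-1-(trimethylsilyl)prop-1-ene
Conditions: CBr4, PPh3, CH2Cl2, 0 °C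
Reagents that add atoms: carbon tetrabromide BrC(Br)(Br)Br
Why: The Appel bromination replaces the primary allylic hydroxyl by SN2 at carbon and leaves the alkene geometry untouched.

**West half**

Step 3
Reactants: 4 4-methoxy-3-methylphenol
Product: 5 4,4-dimethoxy-3-methylcyclohexa-2,5-dien-1-one
Conditions: PhI(OAc)2, MeOH, 0 °C
Reagents that add atoms: methanol CO
Why: Hypervalent-iodine oxidative dearomatisation of a para-methoxyphenol in methanol traps the phenoxenium ion at C5 as the quinone monoketal.

Step 4
Reactants: 5 4,4-dimethoxy-3-methylcyclohexa-2,5-dien-1-one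
Product: 6 4,4-dimethoxy-3-methylcyclohex-2-en-1-one
Conditions: H2 (1 atm), RhCl(PPh3)3 (cat.), benzene–EtOH, rt
Reagents that add atoms: none
Why: Homogeneous hydrogenation discriminates by alkene substitution and should saturate only the disubstituted C6=C7 bond, so that one enone position remains for later conjugate addition.

Step 5
Reactants: 6 4,4-dimethoxy-3-methylcyclohex-2-en-1-one
Product: 8 (R)-4-hydroxy-2-methylcyclohex-2-en-1-one, via ketal alcohol 7 (not isolated)
Conditions: (S)-2-methyl-CBS-oxazaborolidine (cat.), BH3·SMe2, THF, −20 °C; then 1 M HCl, THF, 0 °C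
Reagents that add atoms: water O
Why: In the CBS reduction the alkenyl branch acts as the large group, which should give the (R)-carbinol at C8 by reagent control, and the acidic work-up hydrolyses the allylic ketal so that the enone becomes C5(=O)–C31=C11.

Step 6
Reactants: 8 (R)-4-hydroxy-2-methylcyclohex-2-en-1-one
Product: 9 (R)-4-(tert-butyldimethylsilyloxy)-2-methylcyclohex-2-en-1-one
Conditions: TBSCl, imidazole, DMF, rt
Reagents that add atoms: tert-butyldimethylsilyl chloride CC(C)(C)[Si](C)(C)Cl
Why: Imidazole-promoted silylation installs the bulky β-oriented C8 silyloxy group that steers the next step.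

Step 7
Reactants: 9 (R)-4-(tert-butyldimethylsilyloxy)-2-methylcyclohex-2-en-1-one; 3 (Z)-3-bromo-1-(trimethylsilyl)prop-1-ene
Product: 11 (2R,3R,4R)-4-(tert-butyldimethylsilyloxy)-2-methyl-2-[(Z)-3-(trimethylsilyl)prop-2-enyl]-3-vinylcyclohexan-1-one, via bromomagnesium enolate 10 (not isolated)
Conditions: CH2=CHMgBr, CuBr·SMe2 (cat.), THF, −78 °C; then 3, DMPU, −78 → 0 °C
Reagents that add atoms: vinylmagnesium bromide C=C[Mg]Br
Why: In this conjugate addition–enolate alkylation the vinyl group should add anti to the C8 silyloxy group (sets C11), and the regiodefined enolate should then be alkylated anti to the new vinyl group (sets quaternary C31 with C33 on the β face).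

Step 8
Reactants: 11 the C5 ketone
Product: 12 (1R,2R,3R,4R)-4-(tert-butyldimethylsilyloxy)-2-methyl-2-[(Z)-3-(trimethylsilyl)prop-2-enyl]-3-vinylcyclohexan-1-ol
Conditions: NaBH4, MeOH–CH2Cl2, 0 °C
Reagents that add atoms: none
Why: Borohydride should attack the C5 ketone axially from the β face, away from the axial C32 methyl, which gives the equatorial alcohol (sets C5) cis to C32 and trans to C33.

Step 9
Reactants: 12 the C5 alcohol
Product: 14 C5,C13 diol (vinyl converted into 2-hydroxyethyl), via C13 alkylborane 13 (not isolated)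
Conditions: 9-BBN, THF, 0 °C → rt; then NaOH, H2O2
Reagents that add atoms: hydrogen peroxide OO
Why: In the Brown hydroboration–oxidation 9-BBN selects the monosubstituted vinyl group over the hindered 1,2-disubstituted vinylsilane and places oxygen on terminal C13.

Step 10
Reactants: 14 the C5,C13 diol
Product: 15 C13 pivalate with free C5 hydroxyl
Conditions: PivCl, pyridine, CH2Cl2, 0 °C
Reagents that add atoms: pivaloyl chloride CC(C)(C)C(=O)Cl
Why: Acylation with the bulky acid chloride is selective for the primary C13 hydroxyl over the neopentylic C5 hydroxyl.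

Step 11
Reactants: 15 the C13 pivalate; 16 2-methoxypropene
Product: 17 C5 2-methoxyprop-2-yl ether (mixed acetone ketal) with C8 silyl ether
Conditions: PPTS (cat.), CH2Cl2, 0 °C
Reagents that add atoms: none
Why: Acid-catalysed addition of the hindered alcohol to the enol ether puts C1, C2 and C3 on O4 under conditions that spare the silyl ether and the vinylsilane.

Step 12
Reactants: 17 the mixed ketal silyl ether
Product: 18 mixed ketal with free C8 hydroxyl
Conditions: n-Bu4NF, THF, rt
Reagents that add atoms: none
Why: Fluoride-mediated desilylation cleaves only the O–Si bond, because the mixed ketal and the pivalate are stable to base and the vinylic C–Si bond is not activated.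

Step 13
Reactants: 18 the C8 alcohol
Product: 19 key precursor: C5 2-methoxyprop-2-yl ether, C8 ketone, C11 α-(2-pivaloyloxyethyl), C31 α-methyl and β-(Z)-3-(trimethylsilyl)allyl
Conditions: (n-Pr4N)RuO4 (cat.), NMO, 4 Å molecular sieves, CH2Cl2, rt
Reagents that add atoms: none
Why: The non-acidic Ley–Griffith oxidation spares the mixed ketal and erases the auxiliary C8 stereocentre, while C11 keeps its equatorial, thermodynamically preferred configuration.

Step 14
Reactants: 19 the key precursor
Product: 21 trans-fused oxepene–cyclohexanone with C34=C35 alkene, via oxocarbenium triflate 20 (not isolated)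
Conditions: TMSOTf (0.2 equiv), 2,6-di-tert-butyl-4-methylpyridine, CH2Cl2, −78 → −40 °C
Reagents that add atoms: none
Why: TMSOTf silylates the unhindered methoxy oxygen and expels MeOSiMe3 to leave the dimethyl-substituted oxocarbenium ion 20 on O4; the silicon-bearing carbon C35 then attacks C2, the cation developing at C34 is stabilised by the β C–Si bond, and loss of the silyl group to triflate regenerates both the promoter and the C34=C35 alkene. The closest known reaction type is the vinylsilane-terminated cyclisation of oxocarbenium ions from mixed acetals of 5-silylpent-4-en-1-ols to 2,5,6,7-tetrahydrooxepines, applied here to the less common ketone-derived ion. Ring A closes in the 7-endo mode with respect to the vinylsilane, so both alkene carbons end inside the ring. No stereocentre is formed, and the trans ring fusion follows from the diequatorial O4 and C33 set in steps 7 and 8. The (Z)-geometry is essential, because silicon is replaced with retention and only the (Z)-isomer can place C33 and C2 cis on the ring alkene while its C–Si bond stays aligned with the empty orbital at C34. The step needs loss of methoxide rather than of the C5 alkoxide, which the accessible OMe group secures and which is reversible by recombination if it goes the wrong way, and it needs ipso attack at C35 rather than 6-exo attack through C34, which the β-silicon effect secures, while the hindered pyridine removes adventitious acid that would protodesilylate the terminator.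

Step 15
Reactants: 21 the oxepene ketone
Product: 23 oxepene with C8 β-methyl and α-(axial) triethylsilyloxy group, via lithium alkoxide 22 (not isolated)
Conditions: MeLi, Et2O, −78 °C; then TESOTf, −78 → 0 °C
Reagents that add atoms: methyllithium [Li]C; triethylsilyl triflate CC[Si](CC)(CC)OS(=O)(=O)C(F)(F)F
Why: In this 1,2-addition methyllithium should attack the ketone faster than the pivalate and along the equatorial path from the β face, since the axial path is blocked by the 1,3-diaxial C32 methyl (sets C8), and the alkoxide is silylated in the same flask before any hydride reagent is used.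

Step 16
Reactants: 23 the oxepene silyl ether
Product: 24 C34,C35 β-epoxide
Conditions: mCPBA, NaHCO3, CH2Cl2, 0 °C
Reagents that add atoms: 3-chloroperoxybenzoic acid OOC(=O)c1cccc(Cl)c1
Why: Prilezhaev epoxidation of the only alkene should occur on the β face, anti to the axial C32 methyl that lies gauche to C34 (sets C35).

Step 17
Reactants: 24 the β-epoxide
Product: 25 C35,C13 diol with C8 silyl ether
Conditions: LiEt3BH (excess), THF, 0 → 50 °C
Reagents that add atoms: none
Why: Hydride opens the epoxide by SN2 attack at C34, the carbon remote from quaternary C2 (a Fürst–Plattner-type opening), so the C35–O bond keeps its configuration, and the same reagent reduces off the pivalate.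

Step 18
Reactants: 25 the diol
Product: 26 C13 iodide with free C35 hydroxyl
Conditions: I2, PPh3, imidazole, CH2Cl2, 0 °C
Reagents that add atoms: iodine II
Why: The Garegg–Samuelsson (Appel-type) iodination acts only on the primary alcohol, and the silyl group on O10 prevents closure of a tetrahydrofuran between O10 and C13.

Step 19
Reactants: 26 the iodo alcohol
Product: 27 west iodide with C8 and C35 triethylsilyl ethers
Conditions: TESOTf, 2,6-lutidine, CH2Cl2, −78 → 0 °C
Reagents that add atoms: triethylsilyl triflate CC[Si](CC)(CC)OS(=O)(=O)C(F)(F)F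
Why: Silyl triflate silylation masks the last acidic proton before the lithium–iodine exchange.

**East half**

Step 20
Reactants: 28 (R)-(−)-linalool
Product: 29 (R)-1-methylcyclopent-2-en-1-ol
Conditions: second-generation Hoveyda–Grubbs catalyst (cat.), CH2Cl2, 40 °C
Reagents that add atoms: none
Why: Ring-closing metathesis of the 1,6-diene expels isobutene, closes ring D and leaves the chiral-pool carbinol centre C25 untouched.

Step 21
Reactants: 29 (R)-1-methylcyclopent-2-en-1-ol
Product: 30 cis-epoxy alcohol (C21,C22 epoxide oxygen and O27 both α)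
Conditions: mCPBA, NaHCO3, CH2Cl2, 0 °C
Reagents that add atoms: 3-chloroperoxybenzoic acid OOC(=O)c1cccc(Cl)c1
Why: Hydroxyl-directed (Henbest) epoxidation, reinforced by the C26 methyl that shields the β face, should deliver oxygen syn to the C25 hydroxyl.

Step 22
Reactants: 30 the cis-epoxy alcohol; 31 isobutyronitrile
Product: 33 2-[(1S,2S,3R)-2,3-dihydroxy-3-methylcyclopentyl]-2-methylpropanenitrile, via lithiated isobutyronitrile 32 (not isolated)
Conditions: 31, LDA, THF, −78 °C; then 30, −78 → 50 °C
Reagents that add atoms: none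
Why: The slim tertiary nitrile anion opens the epoxide by SN2 attack with inversion at C22, the carbon remote from the oxido-substituted C25, which places C28 on the β face (sets C22) and builds quaternary C28 together with C14.

Step 23
Reactants: 33 the diol nitrile
Product: 34 C21 ketone (α-ketol nitrile)
Conditions: IBX, EtOAc, 75 °C
Reagents that add atoms: none
Why: IBX oxidises the secondary alcohol of a 1,2-diol to the α-ketol without C–C cleavage.

Step 24
Reactants: 34 the α-ketol nitrile
Product: 35 C21=C20 exocyclic methylene compound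
Conditions: Cp2TiMe2, toluene, 70 °C
Reagents that add atoms: dimethyltitanocene C[Ti](C)(C1C=CC=C1)C1C=CC=C1
Why: The Petasis methylenation runs through a neutral titanium methylidene, so the hindered and epimerisable ketone should be converted without enolisation at C22 and without ionising the new tertiary allylic alcohol.

Step 25
Reactants: 35 the methylene compound
Product: 37 C21 β-allyl nitrile (H21 α, allyl cis to the C28 substituent), via C20 alkylborane 36 (not isolated)
Conditions: 9-BBN, THF, rt; then CH2=CHBr, Pd(dppf)Cl2 (cat.), aq NaOH, THF, 50 °C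
Reagents that add atoms: vinyl bromide C=CBr
Why: 9-BBN should add from the α face, opposite to the C28 substituent and the C26 methyl, which puts H21 on the α face (sets C21), and the B-alkyl Suzuki–Miyaura coupling then makes the C20–C18 bond.

Step 26
Reactants: 37 the allyl nitrile
Product: 39 isopropenyl ketone (C14=O, C16, C17) bearing the C21 allyl group, via N-lithio ketimine 38 (not isolated)
Conditions: 2-bromopropene, t-BuLi, Et2O, −78 °C; then 37, −78 °C → rt; then 1 M HCl, THF, rt
Reagents that add atoms: 2-bromopropene CC(Br)=C; water O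
Why: Addition of an alkenyllithium to the non-enolisable tertiary nitrile stops at the ketimine salt, whose hydrolysis gives the α-methyl enone.

Step 27
Reactants: 39 the dienone
Product: 40 (1R,3aR,8aR)-1-hydroxy-1,4,4,6-tetramethyl-2,3,3a,4,8,8a-hexahydroazulen-5(1H)-one
Conditions: second-generation Grubbs catalyst (cat.), CH2Cl2, reflux
Reagents that add atoms: none
Why: Ring-closing metathesis of the allyl group with the isopropenyl ketone, helped by the cis-1,2 arrangement on ring D and by the gem-dimethyl effect, closes ring C as the trisubstituted C16=C18 enone.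

Step 28
Reactants: 40 the hydroxy enone
Product: 41 east enone with C25 triethylsilyl ether
Conditions: TESOTf, 2,6-lutidine, CH2Cl2, −78 → 0 °C
Reagents that add atoms: triethylsilyl triflate CC[Si](CC)(CC)OS(=O)(=O)C(F)(F)F
Why: Silyl triflate silylation of the tertiary alcohol removes the only acidic proton of the electrophile.

**Union and end game**

Step 29
Reactants: 27 the west iodide; 41 the east enone
Product: 43 C14 tertiary allylic alcohol with the C13–C14 bond, via alkyllithium 42 (not isolated)
Conditions: 27, t-BuLi (2.1 equiv), Et2O–pentane, −78 °C; then 41, −78 → −20 °C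
Reagents that add atoms: none
Why: Lithium–iodine exchange gives the primary alkyllithium, which should add 1,2 to the C14 carbonyl, a carbonyl that has no α-hydrogen.

Step 30
Reactants: 43 the tertiary allylic alcohol
Product: 44 C18 enone with tetrasubstituted C14=C16 alkene
Conditions: (C5H5NH)[CrO3Cl], NaOAc, 4 Å molecular sieves, CH2Cl2, rt
Reagents that add atoms: pyridinium chlorochromate c1cc[nH+]cc1.[O-][Cr](=O)(=O)Cl
Why: In the Babler–Dauben oxidative transposition the chromate ester of the tertiary allylic alcohol shifts by a [3,3] process to C18 and is oxidised there to the enone.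

Step 31
Reactants: 44 the enone
Product: 45 (18R)-allylic alcohol (O19 α)
Conditions: (S)-2-methyl-CBS-oxazaborolidine, BH3·SMe2, toluene, −40 °C
Reagents that add atoms: none
Why: In the CBS reduction the fully substituted alkenyl branch C16 acts as the large group against C20H2, so the reagent rather than the folded bicycle should set C18.

Step 32
Reactants: 45 the tris(silyl) allylic alcohol
Product: 46 tetraol with C14=C16 alkene
Conditions: n-Bu4NF, THF, rt → 40 °C
Reagents that add atoms: none
Why: Fluoride-mediated desilylation frees O10, O27 and O36 under non-acidic conditions that do not ionise the allylic alcohol, and it is done before the acid-sensitive epoxide exists.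

Step 33
Reactants: 46 the tetraol
Product: 47 target CNP0203623.2
Conditions: VO(acac)2 (cat.), t-BuOOH, CH2Cl2, 0 °C
Reagents that add atoms: tert-butyl hydroperoxide CC(C)(C)OO
Why: Vanadium-catalysed epoxidation is directed by the allylic C18 hydroxyl, so the only alkene should be epoxidised syn to O19 on the α face (sets C14 and C16).

**Compound list**
1 | 3-(trimethylsilyl)prop-2-yn-1-ol | C[Si](C)(C)C#CCO | starting material
2 | (Z)-3-(trimethylsilyl)prop-2-en-1-ol | C[Si](C)(C)/C=C\CO | intermediate
3 | (Z)-3-bromo-1-(trimethylsilyl)prop-1-ene | C[Si](C)(C)/C=C\CBr | intermediate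
4 | 4-methoxy-3-methylphenol | COc1ccc(O)cc1C | starting material
5 | 4,4-dimethoxy-3-methylcyclohexa-2,5-dien-1-one | COC1(OC)C=CC(=O)C=C1C | intermediate
6 | 4,4-dimethoxy-3-methylcyclohex-2-en-1-one | COC1(OC)CCC(=O)C=C1C | intermediate
7 | (R)-4,4-dimethoxy-3-methylcyclohex-2-en-1-ol | COC1(OC)CC[C@@H](O)C=C1C | intermediate
8 | (R)-4-hydroxy-2-methylcyclohex-2-en-1-one | O=C1CC[C@@H](O)C=C1C | intermediate
9 | (R)-4-(tert-butyldimethylsilyloxy)-2-methylcyclohex-2-en-1-one | O=C1CC[C@@H](O[Si](C)(C)C(C)(C)C)C=C1C | intermediate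
10 | bromomagnesium C5 enolate of the C11 vinyl adduct | Br[Mg]OC=1CC[C@@H](O[Si](C)(C)C(C)(C)C)[C@H](C=C)C=1C | intermediate
11 | (2R,3R,4R)-4-(tert-butyldimethylsilyloxy)-2-methyl-2-[(Z)-3-(trimethylsilyl)prop-2-enyl]-3-vinylcyclohexan-1-one | O=C1CC[C@@H](O[Si](C)(C)C(C)(C)C)[C@H](C=C)[C@@]1(C)C/C=C\[Si](C)(C)C | intermediate
12 | (1R,2R,3R,4R)-cyclohexanol from 11 (C5 α-OH, equatorial) | O[C@@H]1CC[C@@H](O[Si](C)(C)C(C)(C)C)[C@H](C=C)[C@@]1(C)C/C=C\[Si](C)(C)C | intermediate
13 | C13 B-alkyl-9-borabicyclo[3.3.1]nonane from 12 | O[C@@H]1CC[C@@H](O[Si](C)(C)C(C)(C)C)[C@H](CCB2C3CCCC2CCC3)[C@@]1(C)C/C=C\[Si](C)(C)C | intermediate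
14 | C5,C13 diol | O[C@@H]1CC[C@@H](O[Si](C)(C)C(C)(C)C)[C@H](CCO)[C@@]1(C)C/C=C\[Si](C)(C)C | intermediate
15 | C13 pivalate, free C5 hydroxyl | O[C@@H]1CC[C@@H](O[Si](C)(C)C(C)(C)C)[C@H](CCOC(=O)C(C)(C)C)[C@@]1(C)C/C=C\[Si](C)(C)C | intermediate
16 | 2-methoxypropene | COC(C)=C | starting material
17 | C5 2-methoxyprop-2-yl ether, C8 silyl ether | COC(C)(C)O[C@@H]1CC[C@@H](O[Si](C)(C)C(C)(C)C)[C@H](CCOC(=O)C(C)(C)C)[C@@]1(C)C/C=C\[Si](C)(C)C | intermediate
18 | C5 2-methoxyprop-2-yl ether, free C8 β-hydroxyl | COC(C)(C)O[C@@H]1CC[C@@H](O)[C@H](CCOC(=O)C(C)(C)C)[C@@]1(C)C/C=C\[Si](C)(C)C | intermediate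
19 | key precursor: C5 2-methoxyprop-2-yl ether, C8 ketone, (Z)-vinylsilane | COC(C)(C)O[C@@H]1CCC(=O)[C@H](CCOC(=O)C(C)(C)C)[C@@]1(C)C/C=C\[Si](C)(C)C | intermediate
20 | O4 dimethyl oxocarbenium triflate | CC(C)=[O+][C@@H]1CCC(=O)[C@H](CCOC(=O)C(C)(C)C)[C@@]1(C)C/C=C\[Si](C)(C)C.[O-]S(=O)(=O)C(F)(F)F | intermediate
21 | trans-fused oxepene–cyclohexanone, C34=C35 | CC1(C)O[C@@H]2CCC(=O)[C@H](CCOC(=O)C(C)(C)C)[C@@]2(C)CC=C1 | intermediate
22 | C8 lithium alkoxide | CC1(C)O[C@@H]2CC[C@](C)(O[Li])[C@H](CCOC(=O)C(C)(C)C)[C@@]2(C)CC=C1 | intermediate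
23 | oxepene, C8 β-methyl, α-triethylsilyloxy | CC1(C)O[C@@H]2CC[C@](C)(O[Si](CC)(CC)CC)[C@H](CCOC(=O)C(C)(C)C)[C@@]2(C)CC=C1 | intermediate
24 | C34,C35 β-epoxide | CC1(C)O[C@@H]2CC[C@](C)(O[Si](CC)(CC)CC)[C@H](CCOC(=O)C(C)(C)C)[C@@]2(C)C[C@H]3O[C@@H]13 | intermediate
25 | C35 β-alcohol, C13 alcohol | CC1(C)O[C@@H]2CC[C@](C)(O[Si](CC)(CC)CC)[C@H](CCO)[C@@]2(C)CC[C@H]1O | intermediate
26 | C13 iodide, free C35 hydroxyl | CC1(C)O[C@@H]2CC[C@](C)(O[Si](CC)(CC)CC)[C@H](CCI)[C@@]2(C)CC[C@H]1O | intermediate
27 | west iodide, C8 and C35 triethylsilyl ethers | CC1(C)O[C@@H]2CC[C@](C)(O[Si](CC)(CC)CC)[C@H](CCI)[C@@]2(C)CC[C@H]1O[Si](CC)(CC)CC | intermediate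
28 | (R)-(−)-linalool | C=C[C@](C)(O)CCC=C(C)C | starting material
29 | (R)-1-methylcyclopent-2-en-1-ol | C[C@]1(O)C=CCC1 | intermediate
30 | 2-methyl-6-oxabicyclo[3.1.0]hexan-2-ol, epoxide cis to hydroxyl | C[C@@]1(O)CC[C@@H]2O[C@H]12 | intermediate
31 | isobutyronitrile | CC(C)C#N | starting material
32 | 2-lithio-2-methylpropanenitrile | [Li]C(C)(C)C#N | intermediate
33 | 2-[(1S,2S,3R)-2,3-dihydroxy-3-methylcyclopentyl]-2-methylpropanenitrile | N#CC(C)(C)[C@@H]1CC[C@@](C)(O)[C@H]1O | intermediate
34 | C21 ketone (α-ketol nitrile) | N#CC(C)(C)[C@@H]1CC[C@@](C)(O)C1=O | intermediate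
35 | C21=C20 methylene nitrile | N#CC(C)(C)[C@@H]1CC[C@@](C)(O)C1=C | intermediate
36 | C20 B-alkyl-9-borabicyclo[3.3.1]nonane | N#CC(C)(C)[C@@H]1CC[C@@](C)(O)[C@@H]1CB2C3CCCC2CCC3 | intermediate
37 | C21 β-allyl nitrile | N#CC(C)(C)[C@@H]1CC[C@@](C)(O)[C@@H]1CC=C | intermediate
38 | N-lithio ketimine at C14 | C=C(C)C(=N[Li])C(C)(C)[C@@H]1CC[C@@](C)(O)[C@@H]1CC=C | intermediate
39 | isopropenyl ketone with C21 allyl group | C=C(C)C(=O)C(C)(C)[C@@H]1CC[C@@](C)(O)[C@@H]1CC=C | intermediate
40 | (1R,3aR,8aR)-1-hydroxy-1,4,4,6-tetramethyl-2,3,3a,4,8,8a-hexahydroazulen-5(1H)-one | O=C1C(C)=CC[C@@H]2[C@@H](CC[C@@]2(C)O)C1(C)C | intermediate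
41 | C25 triethylsilyl ether of 40 | O=C1C(C)=CC[C@@H]2[C@@H](CC[C@@]2(C)O[Si](CC)(CC)CC)C1(C)C | intermediate
42 | west C13 alkyllithium | CC1(C)O[C@@H]2CC[C@](C)(O[Si](CC)(CC)CC)[C@H](CC[Li])[C@@]2(C)CC[C@H]1O[Si](CC)(CC)CC | intermediate
43 | C14 tertiary allylic alcohol (C14 not controlled) | CC1(C)O[C@@H]2CC[C@](C)(O[Si](CC)(CC)CC)[C@H](CCC3(O)C(C)=CC[C@@H]4[C@@H](CC[C@@]4(C)O[Si](CC)(CC)CC)C3(C)C)[C@@]2(C)CC[C@H]1O[Si](CC)(CC)CC | intermediate
44 | C18 enone, C14=C16 | CC1(C)O[C@@H]2CC[C@](C)(O[Si](CC)(CC)CC)[C@H](CCC3=C(C)C(=O)C[C@@H]4[C@@H](CC[C@@]4(C)O[Si](CC)(CC)CC)C3(C)C)[C@@]2(C)CC[C@H]1O[Si](CC)(CC)CC | intermediate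
45 | (18R)-allylic alcohol, three triethylsilyl ethers | CC1(C)O[C@@H]2CC[C@](C)(O[Si](CC)(CC)CC)[C@H](CCC3=C(C)[C@H](O)C[C@@H]4[C@@H](CC[C@@]4(C)O[Si](CC)(CC)CC)C3(C)C)[C@@]2(C)CC[C@H]1O[Si](CC)(CC)CC | intermediate
46 | tetraol with C14=C16 alkene | CC1(C)O[C@@H]2CC[C@](C)(O)[C@H](CCC3=C(C)[C@H](O)C[C@@H]4[C@@H](CC[C@@]4(C)O)C3(C)C)[C@@]2(C)CC[C@H]1O | intermediate
47 | CNP0203623.2 | CC1(C)O[C@@H]2CC[C@](C)(O)[C@H](CC[C@@]34O[C@]3(C)[C@H](O)C[C@@H]3[C@@H](CC[C@@]3(C)O)C4(C)C)[C@@]2(C)CC[C@H]1O | target

**Step count**
- Total step count: 33.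
- Longest linear sequence: 22 steps (steps 3–19 and 29–33).

**Steps most likely to fail**

Step 14. The tertiary oxocarbenium ion may lose a proton to give the isopropenyl ether, or fragment to acetone and the C5 alcohol, faster than the hindered C2–C35 bond forms. Protodesilylation of the vinylsilane may also compete. The fallback makes the same C2–C35 bond by palladium catalysis instead of cation chemistry; it sets out from 15 and comes back at 21. Iododesilylation of 15 (NIS, MeCN, 0 °C, retention of geometry) should give the (Z)-vinyl iodide F1. Addition of F1 to 16 (PPTS) gives the mixed ketal F2, and TMSOTf with i-Pr2NEt removes methanol to leave the isopropenyl ether F3. A reductive Heck cyclisation (Pd(OAc)2, PPh3, HCO2Na, Et4NCl, DMF, 80 °C) joins C35 to C2 in the 7-exo mode. The primary alkylpalladium species has no β-hydrogen and is reduced by formate to the second C2 methyl group, which gives the oxepene silyl ether F4. n-Bu4NF then frees the C8 alcohol F5, and (n-Pr4N)RuO4 with NMO oxidises it to 21.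

Step 29. Two hindered partners have to meet. γ-Deprotonation of the enone, conjugate addition at C18, or oxygen-to-carbon silyl migration in the alkyllithium may outrun 1,2-addition at the carbonyl flanked by C28 and C16. The fallback replaces carbonyl addition by cross-coupling; it sets out from 41 and 27 and comes back at 44. Conjugate reduction of 41 with LiBH(s-Bu)3 and trapping of the regiodefined enolate with PhNTf2 should give the tetrasubstituted enol triflate F6. Compound 27 is converted by t-BuLi and B-methoxy-9-BBN into the B-alkylborane F7. B-alkyl Suzuki–Miyaura coupling (Pd(dppf)Cl2, K3PO4, DMF–THF–H2O) gives the C14=C16 alkene F8, which lacks O19. Allylic oxidation of the ring methylene C18, next to the methyl-bearing alkene carbon (CrO3, 3,5-dimethylpyrazole, CH2Cl2, −20 °C), then gives 44.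

Step 16. The seven-membered ring is flexible and the two C2 methyl groups shield both faces, so facial selectivity of the peracid may be poor.

**Further compounds**
F1 | step 14 | (Z)-vinyl iodide from 15 | O[C@@H]1CC[C@@H](O[Si](C)(C)C(C)(C)C)[C@H](CCOC(=O)C(C)(C)C)[C@@]1(C)C/C=C\I
F2 | step 14 | C5 2-methoxyprop-2-yl ether of F1 | COC(C)(C)O[C@@H]1CC[C@@H](O[Si](C)(C)C(C)(C)C)[C@H](CCOC(=O)C(C)(C)C)[C@@]1(C)C/C=C\I
F3 | step 14 | C5 isopropenyl ether | C=C(C)O[C@@H]1CC[C@@H](O[Si](C)(C)C(C)(C)C)[C@H](CCOC(=O)C(C)(C)C)[C@@]1(C)C/C=C\I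
F4 | step 14 | oxepene with C8 silyl ether | CC1(C)O[C@@H]2CC[C@@H](O[Si](C)(C)C(C)(C)C)[C@H](CCOC(=O)C(C)(C)C)[C@@]2(C)CC=C1
F5 | step 14 | oxepene with C8 β-hydroxyl | CC1(C)O[C@@H]2CC[C@@H](O)[C@H](CCOC(=O)C(C)(C)C)[C@@]2(C)CC=C1
F6 | step 29 | east C14 enol triflate | FC(F)(F)S(=O)(=O)OC1=C(C)CC[C@@H]2[C@@H](CC[C@@]2(C)O[Si](CC)(CC)CC)C1(C)C
F7 | step 29 | west C13 B-alkyl-9-borabicyclo[3.3.1]nonane | CC1(C)O[C@@H]2CC[C@](C)(O[Si](CC)(CC)CC)[C@H](CCB3C4CCCC3CCC4)[C@@]2(C)CC[C@H]1O[Si](CC)(CC)CC
F8 | step 29 | coupled C14=C16 alkene without O19 | CC1(C)O[C@@H]2CC[C@](C)(O[Si](CC)(CC)CC)[C@H](CCC3=C(C)CC[C@@H]4[C@@H](CC[C@@]4(C)O[Si](CC)(CC)CC)C3(C)C)[C@@]2(C)CC[C@H]1O[Si](CC)(CC)CC
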